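## Retrosynthetic overview

1. Target ⇐ its dibenzyl ester; the oxirane ⇐ a 14,15-diol acetonide, with C14 bought as D-glyceraldehyde and C13 set from it by Felkin–Anh methyl addition.
2. Ring C ⇐ C8–O bond: visible-light acridinium cation-radical 6-endo hydroetherification of a Δ8(9) tetrasubstituted alkenol, setting C8 and C9 together.
3. C9–C11 ⇐ B-alkyl Suzuki coupling of a ring-B enol triflate (fragment 1) with the hydroborated C11–C16 carbinol (fragment 2).
4. Ring B is bought as (S)-carvone: C4–C5 and C1–C10 come from a one-pot isobutyrate Michael addition/bromoacetate alkylation, with the addition trans to the isopropenyl group, which is then excised. Ring A is never made; the seco-diacid is carried as two benzyl esters.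
5. Ring order: ring B (bought) → ring C (photochemical) → oxirane (last).

Assumption: positions are given in labdane numbering (ring B = C5–C10; ring C = O, C8, C9, C11–C13; oxirane = C14/C15), and (S)-carvone, benzyl isobutyrate, benzyl bromoacetate and 2,3-O-isopropylidene-D-glyceraldehyde are taken as catalogue compounds.

## Route

Step 1
Reactants: 1 (S)-(+)-carvone; 2 benzyl isobutyrate; 3 benzyl bromoacetate
Product: 6 benzyl 2-[(1S,2R,5S)-2-(2-benzyloxy-2-oxoethyl)-2-methyl-3-oxo-5-(prop-1-en-2-yl)cyclohexyl]-2-methylpropanoate, via lithium ester enolate 4 (not isolated), via lithium ketone enolate 5 (not isolated)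
Conditions: 2, LiN(iPr)2, THF, −78 °C; then 1, −78 → 23 °C; then DMPU, 3, −78 → 0 °C
Reagents that add atoms: none
Why: Tandem Michael addition–enolate alkylation: the α,α-disubstituted lithium ester enolate gives the thermodynamic 1,4-adduct by axial attack trans to the isopropenyl group (sets C5), and the regiodefined enolate is then C-alkylated anti to the new bulky C5 substituent (sets quaternary C10 with CH2CO2Bn trans to the C4 unit), so both centres are controlled by the bought carvone centre.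

Step 2
Reactants: 6
Product: 8 benzyl 2-[(1S,2R)-2-(2-benzyloxy-2-oxoethyl)-2-methyl-3-oxocyclohexyl]-2-methylpropanoate, via methoxy hydroperoxide 7 (not isolated)
Conditions: O3, MeOH, −78 °C; then FeSO4·7H2O, PhSH, −78 → 23 °C
Reagents that add atoms: none
Why: Dealkenylative hydrogenation (ozonolysis in MeOH to the α-methoxy hydroperoxide, O–O cleavage by divalent iron, β-scission to a secondary C7 radical plus methyl acetate, then H-atom transfer from PhSH) removes the isopropenyl group once it has done its stereodirecting work, leaving ketone, esters and the C5/C10 centres untouched.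

Step 3
Reactants: 8
Product: 9 benzyl 2-[(1S,2R)-2-(2-benzyloxy-2-oxoethyl)-2,4-dimethyl-3-oxocyclohexyl]-2-methylpropanoate (both C8 epimers)
Conditions: LiN(iPr)2, THF, −78 °C; MeI, −78 → −20 °C
Reagents that add atoms: iodomethane (CI)
Why: Kinetic enolate alkylation at the only enolisable α-carbon (C8) installs C17; the epimer ratio at C8 is irrelevant because this carbon becomes sp2 in step 4.

Step 4
Reactants: 9
Product: 10 benzyl 2-[(1S,2R)-2-(2-benzyloxy-2-oxoethyl)-2,4-dimethyl-3-(trifluoromethanesulfonyloxy)cyclohex-3-en-1-yl]-2-methylpropanoate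
Conditions: KN(SiMe3)2, THF, −78 °C; PhNTf2, −78 → 0 °C
Reagents that add atoms: N-phenylbis(trifluoromethanesulfonimide) (O=S(=O)(N(c1ccccc1)S(=O)(=O)C(F)(F)F)C(F)(F)F)
Why: Enolate O-sulfonylation (enol triflate formation): enolisation is possible only towards C8, so the tetrasubstituted C8=C9 triflate forms regiospecifically, the ketone α-CH being more acidic than the neopentylic ester CH2.

Step 5
Reactants: 11 (R)-2,2-dimethyl-1,3-dioxolane-4-carbaldehyde (2,3-O-isopropylidene-D-glyceraldehyde)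
Product: 12 1-[(4R)-2,2-dimethyl-1,3-dioxolan-4-yl]prop-2-en-1-ol (both carbinol epimers)
Conditions: CH2=CHMgBr, THF, −78 → 0 °C
Reagents that add atoms: vinylmagnesium bromide (C=C[Mg]Br)
Why: Grignard 1,2-addition to the aldehyde; the carbinol configuration is immaterial (oxidised in step 6) and C14 is the bought D-glyceraldehyde centre.

Step 6
Reactants: 12
Product: 13 1-[(4R)-2,2-dimethyl-1,3-dioxolan-4-yl]prop-2-en-1-one
Conditions: Dess–Martin periodinane, NaHCO3, CH2Cl2, 0 → 23 °C; used at once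
Reagents that add atoms: none
Why: Dess–Martin oxidation under buffered, non-basic conditions gives the vinyl ketone without epimerising the α-alkoxy centre C14.

Step 7
Reactants: 13
Product: 14 (2R)-2-[(4R)-2,2-dimethyl-1,3-dioxolan-4-yl]but-3-en-2-ol
Conditions: MeLi, THF, −78 °C
Reagents that add atoms: methyllithium ([Li]C)
Why: Felkin–Anh (polar, non-chelated) 1,2-addition of MeLi to the α-alkoxy ketone, anti to the C14–O bond, sets the C13 carbinol centre (R) under control of the bought C14 centre; the minor C13 epimer is removed by chromatography.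

Step 8
Reactants: 14; 10
Product: 16 benzyl 2-[(1S,2R)-2-(2-benzyloxy-2-oxoethyl)-3-{(3R)-3-[(4R)-2,2-dimethyl-1,3-dioxolan-4-yl]-3-hydroxybutyl}-2,4-dimethylcyclohex-3-en-1-yl]-2-methylpropanoate, via B-alkyl-9-BBN 15 (not isolated)
Conditions: 14, 9-BBN (2.2 equiv), THF, 0 → 23 °C; then 10, Pd(dppf)Cl2 (10 mol%), AsPh3, Cs2CO3, DMF/H2O, 50 °C
Reagents that add atoms: none
Why: Anti-Markovnikov hydroboration of the monosubstituted alkene (one extra equivalent of 9-BBN is consumed by the OH) followed by B-alkyl Suzuki–Miyaura coupling with the enol triflate forms the C9–C11 bond; no stereocentre is made or touched.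

Step 9
Reactants: 16
Product: 17 benzyl 2-[(2R,4aS,5R,6S,8aS)-5-(2-benzyloxy-2-oxoethyl)-2-[(4R)-2,2-dimethyl-1,3-dioxolan-4-yl]-2,5,8a-trimethyloctahydro-2H-chromen-6-yl]-2-methylpropanoate
Conditions: 9-mesityl-10-methylacridinium tetrafluoroborate (5 mol%), PhSSPh (20 mol%), ClCH2CH2Cl, 450 nm LEDs, 25 °C, Ar
Reagents that add atoms: none
Why: Proposed new method: cation-radical 6-endo hydroetherification of a tetrasubstituted cyclohexene by a tethered tertiary alcohol — the excited acridinium (about +2.0 V vs SCE) oxidises only the C8=C9 alkene (about +1.6 V), the C13 hydroxyl adds to C8 (the less congested terminus, C9 being neopentylic beside quaternary C10) on the face opposite the axial C20 methyl, and after proton loss the tertiary C9 radical takes H from PhSH on that same face (the other is blocked by the C20 and C17 methyls), giving net syn H/O addition and the trans-fused ether with C8 and C9 set by C10, which the anti addition of an acid-mediated closure could not give; the closest known reaction type is the acridinium-photocatalysed anti-Markovnikov hydroetherification of trisubstituted alkenols with a thiol H-atom-transfer cocatalyst, not yet shown for tetrasubstituted ring alkenes, for 6-endo closure by a tertiary alcohol, or for setting two contiguous ring-fusion centres.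

Step 10
Reactants: 17
Product: 18 benzyl 2-[(2R,4aS,5R,6S,8aS)-5-(2-benzyloxy-2-oxoethyl)-2-[(1R)-1,2-dihydroxyethyl]-2,5,8a-trimethyloctahydro-2H-chromen-6-yl]-2-methylpropanoate
Conditions: AcOH/H2O 4:1, 40 °C
Reagents that add atoms: none
Why: Acid-catalysed acetonide hydrolysis; the bis-tertiary ether and the benzyl esters are stable to warm aqueous AcOH and no stereocentre is involved.

Step 11
Reactants: 18
Product: 20 benzyl 2-[(2R,4aS,5R,6S,8aS)-5-(2-benzyloxy-2-oxoethyl)-2,5,8a-trimethyl-2-[(2R)-oxiran-2-yl]octahydro-2H-chromen-6-yl]-2-methylpropanoate, via primary tosylate 19 (not isolated)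
Conditions: TsCl, Et3N, Bu2SnO (2 mol%), CH2Cl2, 0 → 23 °C; then DBU, 23 °C
Reagents that add atoms: none
Why: Bu2SnO-catalysed selective sulfonylation of the primary hydroxyl, then intramolecular Williamson etherification (3-exo-tet) by the C14 alkoxide; the C14–O bond is never broken, so the bought configuration is retained in the oxirane.

Step 12
Reactants: 20
Product: 21 2-[(2R,4aS,5R,6S,8aS)-5-(carboxymethyl)-2,5,8a-trimethyl-2-[(2R)-oxiran-2-yl]octahydro-2H-chromen-6-yl]-2-methylpropanoic acid (CNP0160287.1)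
Conditions: H2 (1 atm), Pd/C, EtOAc, 23 °C
Reagents that add atoms: none
Why: Catalytic hydrogenolysis of both benzyl esters under neutral conditions leaves the non-benzylic terminal epoxide and the tertiary ether intact and sets free the diacid.

## Compound list

1 | (S)-(+)-carvone, (5S)-2-methyl-5-(prop-1-en-2-yl)cyclohex-2-en-1-one | CC1=CC[C@@H](CC1=O)C(C)=C | starting material
2 | benzyl isobutyrate (benzyl 2-methylpropanoate) | CC(C)C(=O)OCc1ccccc1 | starting material
3 | benzyl bromoacetate | BrCC(=O)OCc1ccccc1 | starting material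
4 | lithium 1-(benzyloxy)-2-methylprop-1-en-1-olate (ester enolate of 2; not isolated) | [Li+].[O-]C(OCc1ccccc1)=C(C)C | intermediate
5 | lithium (3S,5S)-3-[1-(benzyloxy)-2-methyl-1-oxopropan-2-yl]-2-methyl-5-(prop-1-en-2-yl)cyclohex-1-en-1-olate (not isolated) | [Li+].[O-]C1=C(C)[C@@H](C(C)(C)C(=O)OCc2ccccc2)C[C@H](C(C)=C)C1 | intermediate
6 | benzyl 2-[(1S,2R,5S)-2-(2-benzyloxy-2-oxoethyl)-2-methyl-3-oxo-5-(prop-1-en-2-yl)cyclohexyl]-2-methylpropanoate | O=C1[C@](C)(CC(=O)OCc2ccccc2)[C@@H](C(C)(C)C(=O)OCc2ccccc2)C[C@H](C(C)=C)C1 | intermediate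
7 | benzyl 2-[(1S,2R,5S)-2-(2-benzyloxy-2-oxoethyl)-5-(1-hydroperoxy-1-methoxyethyl)-2-methyl-3-oxocyclohexyl]-2-methylpropanoate (epimers at the peroxy carbon; not isolated) | O=C1[C@](C)(CC(=O)OCc2ccccc2)[C@@H](C(C)(C)C(=O)OCc2ccccc2)C[C@H](C(C)(OC)OO)C1 | intermediate
8 | benzyl 2-[(1S,2R)-2-(2-benzyloxy-2-oxoethyl)-2-methyl-3-oxocyclohexyl]-2-methylpropanoate | O=C1[C@](C)(CC(=O)OCc2ccccc2)[C@@H](C(C)(C)C(=O)OCc2ccccc2)CCC1 | intermediate
9 | benzyl 2-[(1S,2R)-2-(2-benzyloxy-2-oxoethyl)-2,4-dimethyl-3-oxocyclohexyl]-2-methylpropanoate (both C8 epimers) | O=C1[C@](C)(CC(=O)OCc2ccccc2)[C@@H](C(C)(C)C(=O)OCc2ccccc2)CCC1C | intermediate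
10 | benzyl 2-[(1S,2R)-2-(2-benzyloxy-2-oxoethyl)-2,4-dimethyl-3-(trifluoromethanesulfonyloxy)cyclohex-3-en-1-yl]-2-methylpropanoate | CC1=C(OS(=O)(=O)C(F)(F)F)[C@](C)(CC(=O)OCc2ccccc2)[C@@H](C(C)(C)C(=O)OCc2ccccc2)CC1 | intermediate
11 | (R)-2,2-dimethyl-1,3-dioxolane-4-carbaldehyde (2,3-O-isopropylidene-D-glyceraldehyde) | O=C[C@H]1COC(C)(C)O1 | starting material
12 | 1-[(4R)-2,2-dimethyl-1,3-dioxolan-4-yl]prop-2-en-1-ol (both carbinol epimers) | C=CC(O)[C@H]1COC(C)(C)O1 | intermediate
13 | 1-[(4R)-2,2-dimethyl-1,3-dioxolan-4-yl]prop-2-en-1-one | C=CC(=O)[C@H]1COC(C)(C)O1 | intermediate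
14 | (2R)-2-[(4R)-2,2-dimethyl-1,3-dioxolan-4-yl]but-3-en-2-ol | C=C[C@@](C)(O)[C@H]1COC(C)(C)O1 | intermediate
15 | 9-{(3R)-3-[(4R)-2,2-dimethyl-1,3-dioxolan-4-yl]-3-hydroxybutyl}-9-borabicyclo[3.3.1]nonane (not isolated) | C1CC2CCCC(C1)B2CC[C@@](C)(O)[C@H]1COC(C)(C)O1 | intermediate
16 | benzyl 2-[(1S,2R)-2-(2-benzyloxy-2-oxoethyl)-3-{(3R)-3-[(4R)-2,2-dimethyl-1,3-dioxolan-4-yl]-3-hydroxybutyl}-2,4-dimethylcyclohex-3-en-1-yl]-2-methylpropanoate | CC1=C(CC[C@@](C)(O)[C@H]2COC(C)(C)O2)[C@](C)(CC(=O)OCc2ccccc2)[C@@H](C(C)(C)C(=O)OCc2ccccc2)CC1 | intermediate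
17 | benzyl 2-[(2R,4aS,5R,6S,8aS)-5-(2-benzyloxy-2-oxoethyl)-2-[(4R)-2,2-dimethyl-1,3-dioxolan-4-yl]-2,5,8a-trimethyloctahydro-2H-chromen-6-yl]-2-methylpropanoate | CC(C)(C(=O)OCc1ccccc1)[C@H]1CC[C@]2(C)O[C@@](C)([C@H]3COC(C)(C)O3)CC[C@H]2[C@]1(C)CC(=O)OCc1ccccc1 | intermediate
18 | benzyl 2-[(2R,4aS,5R,6S,8aS)-5-(2-benzyloxy-2-oxoethyl)-2-[(1R)-1,2-dihydroxyethyl]-2,5,8a-trimethyloctahydro-2H-chromen-6-yl]-2-methylpropanoate | CC(C)(C(=O)OCc1ccccc1)[C@H]1CC[C@]2(C)O[C@@](C)([C@H](O)CO)CC[C@H]2[C@]1(C)CC(=O)OCc1ccccc1 | intermediate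
19 | benzyl 2-[(2R,4aS,5R,6S,8aS)-5-(2-benzyloxy-2-oxoethyl)-2-[(1R)-1-hydroxy-2-(4-methylbenzenesulfonyloxy)ethyl]-2,5,8a-trimethyloctahydro-2H-chromen-6-yl]-2-methylpropanoate (not isolated) | CC(C)(C(=O)OCc1ccccc1)[C@H]1CC[C@]2(C)O[C@@](C)([C@H](O)COS(=O)(=O)c3ccc(C)cc3)CC[C@H]2[C@]1(C)CC(=O)OCc1ccccc1 | intermediate
20 | benzyl 2-[(2R,4aS,5R,6S,8aS)-5-(2-benzyloxy-2-oxoethyl)-2,5,8a-trimethyl-2-[(2R)-oxiran-2-yl]octahydro-2H-chromen-6-yl]-2-methylpropanoate | CC(C)(C(=O)OCc1ccccc1)[C@H]1CC[C@]2(C)O[C@@](C)([C@H]3CO3)CC[C@H]2[C@]1(C)CC(=O)OCc1ccccc1 | intermediate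
21 | 2-[(2R,4aS,5R,6S,8aS)-5-(carboxymethyl)-2,5,8a-trimethyl-2-[(2R)-oxiran-2-yl]octahydro-2H-chromen-6-yl]-2-methylpropanoic acid (CNP0160287.1) | CC(C)(C(=O)O)[C@H]1CC[C@]2(C)O[C@@](C)([C@H]3CO3)CC[C@H]2[C@]1(C)CC(=O)O | target

## Step count and risk

Total step count: 12. Longest linear sequence: 9 (steps 1–4 and 8–12, from carvone); the side-chain branch is steps 5–7.

The three steps most likely to fail:

**Step 9 (the proposed new step).** The risks are 5-exo closure at C9 to a spiro 9,13-ether, a cis ring fusion, and slow closure because the C14 unit must end up syn-axial to the C17 methyl. The fallback uses only known chemistry, sets out from 9 (and uses borane 15) and comes back at 17; it closes ring C on a Δ7 alkene whose C9 centre is already fixed. IBX in DMSO at 70 °C dehydrogenates 9 to the Δ7-9-ketone F1. Nucleophilic epoxidation (tBuOOH, DBU, CH2Cl2) attacks C7 axially, trans to the C4 side chain, and gives the 7,8-epoxy-9-ketone F2. Wharton transposition (N2H4·H2O, AcOH, MeOH, 0 °C, short contact to spare the esters) gives the 7-hydroxy-Δ8(9)-alkene F3. ClP(O)(OEt)2 with N-methylimidazole gives the 7-diethylphosphate F4. Copper-catalysed γ-selective anti-SN2′ allyl–alkyl coupling with 15 (CuOAc, KOtBu, THF, 50 °C) places the side chain on C9 trans to the departing phosphate and gives the Δ7 alkenol F5. Cobalt-hydride Markovnikov hydroalkoxylation of F5 ([N,N′-bis(3,5-di-tert-butylsalicylidene)ethane-1,2-diaminato]cobalt, N-fluoro-2,4,6-trimethylpyridinium tetrafluoroborate, PhSiH3, PhCF3) then forms the C8–O bond on the face opposite the C20 methyl and gives 17.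

**Step 1.** The risks are 1,2-addition of the ester enolate, enolate scrambling on warming, and sluggish quaternisation next to the bulky C5 group. The fallback sets out from 1 and 2 and comes back at 6, replacing the one-pot lithium enolate process by a stepwise silyl route. Compound 2 is converted (LiN(iPr)2, Me3SiCl, THF, −78 °C) into benzyl trimethylsilyl dimethylketene acetal F6. Mukaiyama–Michael addition of F6 to 1 (Ph3CSbCl6 5 mol%, CH2Cl2, −78 °C) gives, trans to the isopropenyl group, the regiodefined trimethylsilyl enol ether F7. MeLi (THF, 0 °C) unmasks lithium enolate 5 from F7, and 5 is alkylated with 3 (DMPU, −78 → 0 °C) to 6.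

**Step 8.** The risk is slow oxidative addition and transmetalation at a tetrasubstituted triflate flanked by a quaternary carbon, with partial hydrolysis of the less hindered benzyl ester by the aqueous base. The fallback sets out from 14 and 10 and comes back at 16, replacing two-electron transmetalation by radical capture at nickel. Borane 15 (from 14 and 9-BBN) is iodinated (I2, NaOMe, MeOH) to the primary iodide (2R)-2-[(4R)-2,2-dimethyl-1,3-dioxolan-4-yl]-4-iodobutan-2-ol F8. F8 is joined to 10 by nickel-catalysed reductive cross-electrophile coupling (NiBr2(dme), 4,4′-di-tert-butyl-2,2′-bipyridine, Zn powder, DMA, 23 °C) under base-free conditions to give 16.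

## Further compounds

F1 | step 9 | Δ7-9-ketone: benzyl 2-[2-(2-benzyloxy-2-oxoethyl)-2,4-dimethyl-3-oxocyclohex-4-en-1-yl]-2-methylpropanoate, C5 and C10 as in 9 | O=C1[C@](C)(CC(=O)OCc2ccccc2)[C@@H](C(C)(C)C(=O)OCc2ccccc2)CC=C1C
F2 | step 9 | 7,8-epoxy-9-ketone: 7,8-epoxide of F1 with the oxirane oxygen trans to the C20 methyl and to the C4 side chain | O=C1[C@](C)(CC(=O)OCc2ccccc2)[C@@H](C(C)(C)C(=O)OCc2ccccc2)C[C@@H]2O[C@]12C
F3 | step 9 | 7-hydroxy-Δ8(9)-alkene: benzyl 2-[2-(2-benzyloxy-2-oxoethyl)-5-hydroxy-2,4-dimethylcyclohex-3-en-1-yl]-2-methylpropanoate, OH trans to the C20 methyl | CC1=C[C@](C)(CC(=O)OCc2ccccc2)[C@@H](C(C)(C)C(=O)OCc2ccccc2)C[C@@H]1O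
F4 | step 9 | 7-diethylphosphate: diethyl phosphate ester of F3 | CC1=C[C@](C)(CC(=O)OCc2ccccc2)[C@@H](C(C)(C)C(=O)OCc2ccccc2)C[C@@H]1OP(=O)(OCC)OCC
F5 | step 9 | Δ7 alkenol: Δ7 isomer of 16 with 9-H trans to the C20 methyl | C1=C(C)[C@@H](CC[C@@](C)(O)[C@H]2COC(C)(C)O2)[C@](C)(CC(=O)OCc2ccccc2)[C@@H](C(C)(C)C(=O)OCc2ccccc2)C1
F6 | step 1 | benzyl trimethylsilyl dimethylketene acetal, {[1-(benzyloxy)-2-methylprop-1-en-1-yl]oxy}trimethylsilane | CC(C)=C(O[Si](C)(C)C)OCc1ccccc1
F7 | step 1 | trimethylsilyl enol ether: benzyl 2-methyl-2-[(1S,5S)-2-methyl-5-(prop-1-en-2-yl)-3-(trimethylsilyloxy)cyclohex-2-en-1-yl]propanoate | C[Si](C)(C)OC1=C(C)[C@@H](C(C)(C)C(=O)OCc2ccccc2)C[C@H](C(C)=C)C1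
F8 | step 8 | (2R)-2-[(4R)-2,2-dimethyl-1,3-dioxolan-4-yl]-4-iodobutan-2-ol | ICC[C@@](C)(O)[C@H]1COC(C)(C)O1
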